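**Plan**
1. Retrosynthesis: cut C12–C13 (Suzuki–Miyaura) and C11=C12 (Takai–Utimoto), take C11 back to one of two methyl groups on C9 (hydroxyl-directed C–H oxidation), add a temporary C2 carbonyl, remove the two esters, return the 7,8-diol to C7=C8 and C6–OH to C6=O. This gives a trans-fused decalin-3,7-diene-2,6-dione.
2. This dienedione is cut at C5–C10 and C3=C4 in one operation. The enabling feature: C5, the quaternary atom shared by rings A and B, lies between C4 and C6 (the central carbon of a latent 2-methyl-1,3-diketone) and C10 is β to C2 through C1, so an open chain C3–C2–C1=C10–C9–C8=C7–C6–C5–C4 can fold by Michael addition (ring B) and then olefination (ring A).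
3. Forward: the chain is built from prenylmagnesium chloride, a Weinreb amide, 3-methylpentane-2,4-dione and a ketophosphonate, and is stored as a racemic dihydropyranone (a temporary ring: the oxa-Michael adduct of the Z enone). A base cascade opens it, closes ring B (C5–C10) and then ring A (C3=C4).
4. Stereochemistry: C5 and C10 come from a chiral ion-pair catalyst acting on an achiral, equilibrating enolate. C6 is set by hydride attack anti to the axial C5 methyl, C7/C8 by OsO4 on the α face, C9 by delivery from the axial 8α-OH to the cis methyl group, and both E alkenes by E-selective olefinations.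
5. Helpers: the C2 carbonyl activates the acceptor, carries the phosphonate and shields C3=C4 from OsO4; it leaves as a dithiolane with Raney Ni. No protecting groups are used.

Key step: step 6

Remark: clerodane numbering of the target (C1–C10 decalin, C11–C16 side chain, C17–C20 methyls) is used for the atoms of every intermediate; β is the face of the C5 methyl group.
Assumption: the pseudo-enantiomer of the cinchona catalyst of step 6 is chosen so that it exposes the enolate face that leads to the (4aR,8aR) product.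

**Step 1**
Reactants: 1 prenylmagnesium chloride; 2 N-methoxy-N-methylacetamide
Product: 3 3,3-dimethylpent-4-en-2-one
Conditions: THF, −78 → 0 °C; aq. NH4Cl
Reagents that add atoms: none
Why: Allylic Grignard reagents attack carbonyl electrophiles through the γ-carbon (SE2′, allyl transposition), so the prenyl reagent gives the α,α-dimethylallyl ketone, and the chelated adduct of the Weinreb amide stops at the ketone (Weinreb ketone synthesis).

**Step 2**
Reactants: 3 3,3-dimethylpent-4-en-2-one; 4 3-methylpentane-2,4-dione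
Product: 6 rac-2,5,6-trimethyl-2-(2-methylbut-3-en-2-yl)-2,3-dihydro-4H-pyran-4-one, via aldol adduct 5 (not isolated)
Conditions: 4, LiN(i-Pr)2 (2.2 equiv), THF, 0 °C; CeCl3, −78 °C; then 3, −78 °C; aq. HCl; then TsOH·H2O (cat.), CH2Cl2, rt
Reagents that add atoms: none
Why: The terminal carbanion of the diketone dianion, made less basic by CeCl3, adds to the hindered methyl ketone (dianion aldol addition), and acid closes the tertiary hydroxyl onto the C4 carbonyl and dehydrates the hemiketal to the dihydropyranone (cyclodehydration), whose C8 stereocentre is racemic and is erased again in step 6.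

**Step 3**
Reactants: 6 rac-2,5,6-trimethyl-2-(2-methylbut-3-en-2-yl)-2,3-dihydro-4H-pyran-4-one
Product: 7 rac-2-methyl-2-(2,5,6-trimethyl-4-oxo-3,4-dihydro-2H-pyran-2-yl)propanal
Conditions: OsO4 (2 mol%), NaIO4, 2,6-lutidine, dioxane/H2O, rt
Reagents that add atoms: osmium tetroxide, O=[Os](=O)(=O)=O (delivers the aldehyde oxygen; catalytic); sodium periodate, [Na+].[O-][I](=O)(=O)=O (re-forms OsO4 and cleaves the diol)
Why: In this Lemieux–Johnson cleavage OsO4 dihydroxylates the monosubstituted vinyl group much faster than the tetrasubstituted, carbonyl-conjugated enol-ether double bond, and periodate cleaves the diol to the non-enolisable aldehyde.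

**Step 4**
Reactants: 7 rac-2-methyl-2-(2,5,6-trimethyl-4-oxo-3,4-dihydro-2H-pyran-2-yl)propanal; 8 dimethyl (2-oxopropyl)phosphonate
Product: 9 dimethyl [4-hydroxy-5-methyl-2-oxo-5-(2,5,6-trimethyl-4-oxo-3,4-dihydro-2H-pyran-2-yl)hexyl]phosphonate (diastereomer mixture)
Conditions: 8, NaH then n-BuLi, THF, 0 °C; then 7, −78 °C; aq. NH4Cl
Reagents that add atoms: none
Why: The 1,3-dianion of the β-ketophosphonate reacts at its terminal carbon and, at −78 °C, far faster with the aldehyde than with the vinylogous ester (dianion aldol addition); the new carbinol centre is a mixture and is removed in step 5.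

**Step 5**
Reactants: 9 dimethyl [4-hydroxy-5-methyl-2-oxo-5-(2,5,6-trimethyl-4-oxo-3,4-dihydro-2H-pyran-2-yl)hexyl]phosphonate
Product: 11 rac-dimethyl [(3E)-5-methyl-2-oxo-5-(2,5,6-trimethyl-4-oxo-3,4-dihydro-2H-pyran-2-yl)hex-3-en-1-yl]phosphonate, via mesylate 10 (not isolated)
Conditions: MsCl, Et3N, CH2Cl2, 0 °C → rt
Reagents that add atoms: none
Why: Mesylation followed by E1cB elimination of the β-mesyloxy ketone gives the conjugated E enone (the geometry trans to the quaternary carbon is the stable one), and Et3N is too weak a base to open the dihydropyranone.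

**Step 6**
Reactants: 11 rac-dimethyl [(3E)-5-methyl-2-oxo-5-(2,5,6-trimethyl-4-oxo-3,4-dihydro-2H-pyran-2-yl)hex-3-en-1-yl]phosphonate
Product: 14 (4aR,8aR)-4,4a,7,8,8-pentamethyl-4a,8a-dihydronaphthalene-2,5(1H,8H)-dione, via ring-opened enolate 12 (not isolated), via Michael adduct 13 (not isolated)
Conditions: N-(9-anthracenylmethyl)-O-allylcinchoninium or -cinchonidinium bromide (10 mol%; one salt, selected for the drawn configuration), Cs2CO3 (2 equiv), toluene (0.01 M), 0 → 40 °C
Reagents that add atoms: none
Why: Proposed new method: carbonate removes H-7 and the diketone enolate leaves from C8 (retro-oxa-Michael, as in the base-induced opening of a flavanone to a chalcone) to give enolate 12, whose E and Z enone isomers and C5 epimers interconvert by reclosure to the dihydropyranone, so the whole mixture drains through the only isomer that can cyclize, the Z enone; its C5 then adds to C10 of the E-enone arm (closest known asymmetric reaction type: Michael addition of 2-alkyl-1,3-dicarbonyl compounds to enones under chiral phase-transfer catalysis), the enolate of 13 passes its charge to the phosphonate carbon C3, and intramolecular HWE olefination of the C4 acetyl group forms C3=C4 (closest known cascades: internal Michael/aldol double annulation of acyclic keto-enones and tandem Michael/HWE cyclohexene syntheses). Ring B closes in a 6-(enolendo)-exo-trig Michael mode and ring A by 6-exo-trig addition of the phosphonate carbanion to the ketone followed by loss of dimethyl phosphate, which makes the sequence irreversible. C5 is set by the face of the planar diketone enolate left open in its ion pair with the cinchona-derived cation, and C10 follows from C5 through a chair-like transition state in which the enone arm lies pseudo-equatorial and anti to the C5–C6 bond, so that C1 and the acetyl group end up trans and the decalin is trans-fused. The step needs C- rather than O-attack, the anti Michael adduct, olefination at C4 rather than aldol closure onto C2 or C6, and one enantiomer; these are secured by the reversibility of both O-attacks, by the bulky cation that fills the sector between the two enolate oxygens and keeps the enone arm out of it, by placing the only stabilized carbanion on C3 (closure onto C6 would give a bridgehead alkene), and by the catalyst, while the gem-dimethyl C9 is not stereogenic and cannot bias either face.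

**Step 7**
Reactants: 14 (4aR,8aR)-4,4a,7,8,8-pentamethyl-4a,8a-dihydronaphthalene-2,5(1H,8H)-dione
Product: 16 (4aR,5S,8aR)-5-hydroxy-4,4a,7,8,8-pentamethyl-4a,5,8,8a-tetrahydronaphthalen-2(1H)-one, via lithium dienolate 15 (not isolated)
Conditions: LiN(i-Pr)2 (1.1 equiv), THF, −78 °C; then i-Bu2AlH (1.5 equiv), −78 °C; aq. KNa tartrate
Reagents that add atoms: none
Why: Kinetic deprotonation at C1 masks the enolisable C2 enone as its cross-conjugated lithium dienolate, while the C6 enone, which has no α′-hydrogen, stays free and is reduced 1,2 by i-Bu2AlH from the α face, anti to the axial C5 methyl group (axial attack), giving the equatorial 6β-alcohol; work-up returns the C2 enone (ketone masking as enolate, hydride reduction).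

**Step 8**
Reactants: 16 (4aR,5S,8aR)-5-hydroxy-4,4a,7,8,8-pentamethyl-4a,5,8,8a-tetrahydronaphthalen-2(1H)-one
Product: 17 6β-acetate of 16
Conditions: Ac2O, DMAP, pyridine, CH2Cl2, rt
Reagents that add atoms: acetic anhydride, CC(=O)OC(C)=O
Why: DMAP-catalysed acyl transfer esterifies the only hydroxyl group with retention at C6.

**Step 9**
Reactants: 17 6β-acetate of 16
Product: 18 6β-acetoxy-7α,8α-dihydroxy-4,5β,8β,9,9-pentamethyl-trans-decal-3-en-2-one
Conditions: OsO4 (5 mol%), N-methylmorpholine N-oxide, acetone/H2O, rt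
Reagents that add atoms: osmium tetroxide, O=[Os](=O)(=O)=O (delivers both oxygens; catalytic); N-methylmorpholine N-oxide, C[N+]1([O-])CCOCC1 (re-forms OsO4)
Why: Catalytic syn-dihydroxylation takes the C7=C8 bond because C3=C4 is deactivated as part of the C2 enone, and OsO4 comes from the α face, anti to the allylic 6β-acetoxy group and to the axial β-methyl groups on C9 and C5, which sets the cis 7α,8α-diol.

**Step 10**
Reactants: 18 6β-acetoxy-7α,8α-dihydroxy-4,5β,8β,9,9-pentamethyl-trans-decal-3-en-2-one
Product: 19 6β-acetoxy-8α-hydroxy-7α-isobutyryloxy-4,5β,8β,9,9-pentamethyl-trans-decal-3-en-2-one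
Conditions: i-PrCOCl, pyridine, DMAP (cat.), CH2Cl2, 0 °C
Reagents that add atoms: isobutyryl chloride, CC(C)C(Cl)=O
Why: Nucleophile-catalysed acylation takes the secondary 7-hydroxyl, while the tertiary, axial 8-hydroxyl next to the quaternary C9 does not react at 0 °C.

**Step 11**
Reactants: 19 6β-acetoxy-8α-hydroxy-7α-isobutyryloxy-4,5β,8β,9,9-pentamethyl-trans-decal-3-en-2-one
Product: 20 spiro-1,3-dithiolane (2,2-ethylenedithio ketal) of 19
Conditions: HS(CH2)2SH, BF3·OEt2, CH2Cl2, 0 °C
Reagents that add atoms: ethane-1,2-dithiol, SCCS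
Why: Lewis-acid-catalysed dithioketalisation converts the only ketone into its dithiolane without moving the C3=C4 bond, the esters and the tertiary alcohol being inert under these conditions.

**Step 12**
Reactants: 20 spiro-1,3-dithiolane of 19
Product: 21 6β-acetoxy-8α-hydroxy-7α-isobutyryloxy-4,5β,8β,9,9-pentamethyl-trans-decal-3-ene
Conditions: Raney Ni (W-2, deactivated), EtOH, rt
Reagents that add atoms: none
Why: Raney Ni hydrogenolyses both C–S bonds (Mozingo reduction), replacing the helper carbonyl by CH2 and leaving the hindered trisubstituted alkene in place, as in the classical conversion of enone thioketals into alkenes.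

**Step 13**
Reactants: 21 6β-acetoxy-8α-hydroxy-7α-isobutyryloxy-4,5β,8β,9,9-pentamethyl-trans-decal-3-ene
Product: 24 6β-acetoxy-8α-hydroxy-9α-hydroxymethyl-7α-isobutyryloxy-4,5β,8β,9β-tetramethyl-trans-decal-3-ene, via hydridosilyl ether 22 (not isolated), via oxasilolane 23 (not isolated)
Conditions: [Ir(cod)OMe]2 (cat.), Et2SiH2, THF, rt; then [Ir(cod)OMe]2 (cat.), 3,4,7,8-tetramethyl-1,10-phenanthroline, norbornene, THF, 100 °C; then 30% H2O2, KHCO3, THF/MeOH, rt → 40 °C
Reagents that add atoms: hydrogen peroxide, OO (the C11 oxygen); diethylsilane, CC[SiH2]CC, adds silicon only to 22 and 23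
Why: The tertiary 8α-hydroxyl is silylated to its hydridosilyl ether, iridium activates the one primary γ C–H bond that can close a five-membered ring (that of the equatorial 9α-methyl group gauche to the axial oxygen, the axial 9β-methyl being anti), and Tamao–Fleming oxidation of the oxasilolane gives the 1,3-diol, which makes C9 stereogenic with the hydroxymethyl group α (hydroxyl-directed C–H silylation/oxidation).

**Step 14**
Reactants: 24 6β-acetoxy-8α-hydroxy-9α-hydroxymethyl-7α-isobutyryloxy-4,5β,8β,9β-tetramethyl-trans-decal-3-ene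
Product: 25 9α-formyl analogue of 24 (C11 aldehyde)
Conditions: Dess–Martin periodinane, NaHCO3, CH2Cl2, 0 °C → rt
Reagents that add atoms: none
Why: Dess–Martin oxidation converts the primary alcohol into the aldehyde under buffered, non-basic conditions, so the tertiary alcohol is untouched and retro-aldol cleavage is avoided.

**Step 15**
Reactants: 25 9α-formyl analogue of 24; 26 2-(dichloromethyl)-4,4,5,5-tetramethyl-1,3,2-dioxaborolane
Product: 27 9α-[(E)-2-(4,4,5,5-tetramethyl-1,3,2-dioxaborolan-2-yl)ethenyl] analogue of 24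
Conditions: CrCl2 (8 equiv), LiI, THF, rt
Reagents that add atoms: none
Why: In the Takai–Utimoto olefination the gem-dichromium species made from 26 and CrCl2 adds to the aldehyde and eliminates to the E-alkenylboronate, and the reagent is non-basic and tolerates the free hydroxyl and the esters.

**Step 16**
Reactants: 27 9α-[(E)-2-(pinacolboryl)ethenyl] analogue of 24; 28 4-bromofuran-2(5H)-one
Product: 29 CNP0207114.1 (target)
Conditions: Pd(PPh3)4 (5 mol%), K3PO4, THF/H2O, 50 °C
Reagents that add atoms: none
Why: In this Suzuki–Miyaura coupling, oxidative addition of the bromobutenolide to zerovalent palladium, transmetalation of the alkenylboronate and reductive elimination join C12 to C13 with retention of the E geometry.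

**Compound list**
1 | prenylmagnesium chloride (3-methylbut-2-en-1-ylmagnesium chloride) | CC(C)=CC[Mg]Cl | starting material
2 | N-methoxy-N-methylacetamide | CC(=O)N(C)OC | starting material
3 | 3,3-dimethylpent-4-en-2-one | CC(=O)C(C)(C)C=C | intermediate
4 | 3-methylpentane-2,4-dione | CC(=O)C(C)C(C)=O | starting material
5 | 6-hydroxy-3,6,7,7-tetramethylnon-8-ene-2,4-dione (aldol adduct, stereoisomer mixture) | CC(=O)C(C)C(=O)CC(C)(O)C(C)(C)C=C | intermediate (not isolated)
6 | rac-2,5,6-trimethyl-2-(2-methylbut-3-en-2-yl)-2,3-dihydro-4H-pyran-4-one | CC1=C(C)C(=O)CC(C)(O1)C(C)(C)C=C | intermediate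
7 | rac-2-methyl-2-(2,5,6-trimethyl-4-oxo-3,4-dihydro-2H-pyran-2-yl)propanal | CC1=C(C)C(=O)CC(C)(O1)C(C)(C)C=O | intermediate
8 | dimethyl (2-oxopropyl)phosphonate | CC(=O)CP(=O)(OC)OC | starting material
9 | dimethyl [4-hydroxy-5-methyl-2-oxo-5-(2,5,6-trimethyl-4-oxo-3,4-dihydro-2H-pyran-2-yl)hexyl]phosphonate (diastereomer mixture) | CC1=C(C)C(=O)CC(C)(O1)C(C)(C)C(O)CC(=O)CP(=O)(OC)OC | intermediate
10 | 4-O-methanesulfonate of 9 | CC1=C(C)C(=O)CC(C)(O1)C(C)(C)C(OS(C)(=O)=O)CC(=O)CP(=O)(OC)OC | intermediate (not isolated)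
11 | rac-dimethyl [(3E)-5-methyl-2-oxo-5-(2,5,6-trimethyl-4-oxo-3,4-dihydro-2H-pyran-2-yl)hex-3-en-1-yl]phosphonate | CC1=C(C)C(=O)CC(C)(O1)C(C)(C)/C=C/C(=O)CP(=O)(OC)OC | intermediate
12 | dimethyl [(3E,6Z)-5,5,6,9-tetramethyl-2,8,10-trioxoundeca-3,6-dien-1-yl]phosphonate (present as its diketone enolate; the carbon between the two ketones is configurationally labile) | CC(=O)C(C)C(=O)/C=C(/C)C(C)(C)/C=C/C(=O)CP(=O)(OC)OC | intermediate (not isolated)
13 | dimethyl {3-[(1R,6R)-6-acetyl-2,2,3,6-tetramethyl-5-oxocyclohex-3-en-1-yl]-2-oxopropyl}phosphonate | O=C1C=C(C)C(C)(C)[C@@H](CC(=O)CP(=O)(OC)OC)[C@]1(C)C(C)=O | intermediate (not isolated)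
14 | (4aR,8aR)-4,4a,7,8,8-pentamethyl-4a,8a-dihydronaphthalene-2,5(1H,8H)-dione (trans-fused) | O=C1C=C(C)C(C)(C)[C@H]2CC(=O)C=C(C)[C@]12C | intermediate
15 | lithium dienolate of 14 (C1=C2(OLi)–C3=C4) | O=C1C=C(C)C(C)(C)[C@H]2C=C(O[Li])C=C(C)[C@]12C | intermediate (not isolated)
16 | (4aR,5S,8aR)-5-hydroxy-4,4a,7,8,8-pentamethyl-4a,5,8,8a-tetrahydronaphthalen-2(1H)-one (6β-alcohol) | O[C@H]1C=C(C)C(C)(C)[C@H]2CC(=O)C=C(C)[C@]12C | intermediate
17 | 6β-acetate of 16 | CC(=O)O[C@H]1C=C(C)C(C)(C)[C@H]2CC(=O)C=C(C)[C@]12C | intermediate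
18 | 6β-acetoxy-7α,8α-dihydroxy-4,5β,8β,9,9-pentamethyl-trans-decal-3-en-2-one | CC(=O)O[C@H]1[C@H](O)[C@](C)(O)C(C)(C)[C@H]2CC(=O)C=C(C)[C@]12C | intermediate
19 | 6β-acetoxy-8α-hydroxy-7α-isobutyryloxy-4,5β,8β,9,9-pentamethyl-trans-decal-3-en-2-one | CC(=O)O[C@H]1[C@H](OC(=O)C(C)C)[C@](C)(O)C(C)(C)[C@H]2CC(=O)C=C(C)[C@]12C | intermediate
20 | spiro-1,3-dithiolane (2,2-ethylenedithio ketal) of 19 | CC(=O)O[C@H]1[C@H](OC(=O)C(C)C)[C@](C)(O)C(C)(C)[C@H]2CC3(SCCS3)C=C(C)[C@]12C | intermediate
21 | 6β-acetoxy-8α-hydroxy-7α-isobutyryloxy-4,5β,8β,9,9-pentamethyl-trans-decal-3-ene | CC(=O)O[C@H]1[C@H](OC(=O)C(C)C)[C@](C)(O)C(C)(C)[C@H]2CCC=C(C)[C@]12C | intermediate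
22 | 8-O-diethyl(hydrido)silyl ether of 21 | CC(=O)O[C@H]1[C@H](OC(=O)C(C)C)[C@](C)(O[SiH](CC)CC)C(C)(C)[C@H]2CCC=C(C)[C@]12C | intermediate (not isolated)
23 | 1,2-oxasilolane joining O8 and C11 through SiEt2 | CC(=O)O[C@H]1[C@H](OC(=O)C(C)C)[C@]3(C)O[Si](CC)(CC)C[C@]3(C)[C@H]2CCC=C(C)[C@]12C | intermediate (not isolated)
24 | 6β-acetoxy-8α-hydroxy-9α-hydroxymethyl-7α-isobutyryloxy-4,5β,8β,9β-tetramethyl-trans-decal-3-ene | CC(=O)O[C@H]1[C@H](OC(=O)C(C)C)[C@](C)(O)[C@](C)(CO)[C@H]2CCC=C(C)[C@]12C | intermediate
25 | 9α-formyl analogue of 24 | CC(=O)O[C@H]1[C@H](OC(=O)C(C)C)[C@](C)(O)[C@](C)(C=O)[C@H]2CCC=C(C)[C@]12C | intermediate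
26 | 2-(dichloromethyl)-4,4,5,5-tetramethyl-1,3,2-dioxaborolane | ClC(Cl)B1OC(C)(C)C(C)(C)O1 | starting material
27 | 9α-[(E)-2-(4,4,5,5-tetramethyl-1,3,2-dioxaborolan-2-yl)ethenyl] analogue of 24 | CC(=O)O[C@H]1[C@H](OC(=O)C(C)C)[C@](C)(O)[C@](C)(/C=C/B3OC(C)(C)C(C)(C)O3)[C@H]2CCC=C(C)[C@]12C | intermediate
28 | 4-bromofuran-2(5H)-one | BrC1=CC(=O)OC1 | starting material
29 | CNP0207114.1 | CC(=O)O[C@H]1[C@H](OC(=O)C(C)C)[C@](C)(O)[C@](C)(/C=C/C2=CC(=O)OC2)[C@H]2CCC=C(C)[C@]12C | target

**Totals**
Total steps: 16. Longest linear sequence: 16 steps (from 1 and 2).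

**Steps most likely to fail**

Step 6. The dihydropyranone may open too slowly under the weakly basic ion-pair conditions, and the ion pair may discriminate the enolate faces, or the anti versus syn Michael topology, poorly. Fallback (sets out from 11, comes back at 16): the ring system is made without a chiral controller and the enantiomers are separated afterwards. Cs2CO3 with 18-crown-6 in MeCN at 50 °C runs the same sequence of individually known steps (flavanone-type ring opening, internal Michael addition of a 2-alkyl-1,3-diketone, intramolecular HWE) and gives racemic trans-dienedione F1. Masking and reduction as in step 7 give racemic 6β-alcohol F2. Esterification with (S)-2-methoxy-2-phenylacetic acid (DCC, DMAP) gives two diastereomeric esters, which are separated by chromatography; mandelate ester F3, derived from the (4aR,5S,8aR)-alcohol, is hydrolysed with LiOH in THF/H2O to 16.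

Step 13. C–H insertion at the neopentyl methyl group may be outrun by catalyst deactivation or by reaction at the alkene, and the basic peroxide of the oxidation stage may cleave or shift the ester groups. Fallback (sets out from 4, which is used as before together with 8, and comes back at 24; ketone 3 is replaced): the C11 oxygen is carried from the start instead of being introduced by C–H oxidation. Iridium-catalysed enantioselective tert-(hydroxy)prenylation of ethanol with isoprene monoxide ([Ir(cod)Cl]2, the Tol-BINAP enantiomer that gives the 2S product, 4-chloro-3-nitrobenzoic acid, K3PO4, THF, 60 °C) gives diol F4. t-BuPh2SiCl/imidazole gives primary silyl ether F5, and Dess–Martin oxidation gives ketone F6, the oxygenated counterpart of 3. F6 then follows steps 2–12 unchanged: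
- the dianion of 4 and then TsOH give dihydropyranone F7;
- OsO4/NaIO4 gives aldehyde F8;
- the dianion of 8 gives aldol F9;
- MsCl/Et3N gives enone phosphonate F10;
- the cascade of step 6 gives dienedione F11 (C9 is now already stereogenic, and the ion-pair catalyst still chooses the enolate face);
- the later steps give allylic alcohol F12, acetate F13, diol F14, isobutyrate F15, dithiolane F16 and, after Raney Ni, silyl ether F17.

HF·pyridine removes the silyl group from F17 and delivers 24.

Step 2. Proton transfer from the hindered, enolisable methyl ketone to the strongly basic dianion, or retro-aldol of the tertiary alkoxide on warming, may outrun productive addition. Fallback (sets out from 4, comes back at 6): the strongly basic dianion is replaced by a neutral nucleophile under Lewis-acid activation. Me3SiOTf/Et3N converts 4 into bis(silyl) dienol ether F18, which adds through its terminal carbon to ketone 3 with TiCl4 in CH2Cl2 at −78 °C (vinylogous Mukaiyama aldol addition). Aqueous work-up gives 5, which TsOH closes to 6 as in step 2.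

**Further compounds**
F1 | step 6 | racemic trans-4,4a,7,8,8-pentamethyl-4a,8a-dihydronaphthalene-2,5(1H,8H)-dione (both enantiomers) | O=C1C=C(C)C(C)(C)[C@H]2CC(=O)C=C(C)[C@]12C.O=C1C=C(C)C(C)(C)[C@@H]2CC(=O)C=C(C)[C@@]12C
F2 | step 6 | racemic 6β-alcohol (both enantiomers of 16) | O[C@H]1C=C(C)C(C)(C)[C@H]2CC(=O)C=C(C)[C@]12C.O[C@@H]1C=C(C)C(C)(C)[C@@H]2CC(=O)C=C(C)[C@@]12C
F3 | step 6 | (S)-2-methoxy-2-phenylacetate of 16 | CO[C@H](C(=O)O[C@H]1C=C(C)C(C)(C)[C@H]2CC(=O)C=C(C)[C@]12C)c1ccccc1
F4 | step 13 | (2S)-2-ethenyl-2-methylbutane-1,3-diol (carbinol configuration not needed; oxidised later) | CC(O)[C@](C)(CO)C=C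
F5 | step 13 | 1-O-tert-butyldiphenylsilyl ether of F4 | CC(O)[C@](C)(CO[Si](c1ccccc1)(c1ccccc1)C(C)(C)C)C=C
F6 | step 13 | (3S)-3-[(tert-butyldiphenylsilyloxy)methyl]-3-methylpent-4-en-2-one | CC(=O)[C@](C)(CO[Si](c1ccccc1)(c1ccccc1)C(C)(C)C)C=C
F7 | step 13 | silyloxymethyl analogue of 6 (C8 epimers) | CC1=C(C)C(=O)CC(C)(O1)[C@](C)(CO[Si](c2ccccc2)(c2ccccc2)C(C)(C)C)C=C
F8 | step 13 | silyloxymethyl analogue of 7 | CC1=C(C)C(=O)CC(C)(O1)[C@](C)(CO[Si](c2ccccc2)(c2ccccc2)C(C)(C)C)C=O
F9 | step 13 | silyloxymethyl analogue of 9 | CC1=C(C)C(=O)CC(C)(O1)[C@](C)(CO[Si](c2ccccc2)(c2ccccc2)C(C)(C)C)C(O)CC(=O)CP(=O)(OC)OC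
F10 | step 13 | silyloxymethyl analogue of 11 | CC1=C(C)C(=O)CC(C)(O1)[C@](C)(CO[Si](c2ccccc2)(c2ccccc2)C(C)(C)C)/C=C/C(=O)CP(=O)(OC)OC
F11 | step 13 | 9α-silyloxymethyl analogue of 14 | O=C1C=C(C)[C@](C)(CO[Si](c3ccccc3)(c3ccccc3)C(C)(C)C)[C@H]2CC(=O)C=C(C)[C@]12C
F12 | step 13 | 9α-silyloxymethyl analogue of 16 | O[C@H]1C=C(C)[C@](C)(CO[Si](c3ccccc3)(c3ccccc3)C(C)(C)C)[C@H]2CC(=O)C=C(C)[C@]12C
F13 | step 13 | 9α-silyloxymethyl analogue of 17 | CC(=O)O[C@H]1C=C(C)[C@](C)(CO[Si](c3ccccc3)(c3ccccc3)C(C)(C)C)[C@H]2CC(=O)C=C(C)[C@]12C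
F14 | step 13 | 9α-silyloxymethyl analogue of 18 | CC(=O)O[C@H]1[C@H](O)[C@](C)(O)[C@](C)(CO[Si](c3ccccc3)(c3ccccc3)C(C)(C)C)[C@H]2CC(=O)C=C(C)[C@]12C
F15 | step 13 | 9α-silyloxymethyl analogue of 19 | CC(=O)O[C@H]1[C@H](OC(=O)C(C)C)[C@](C)(O)[C@](C)(CO[Si](c3ccccc3)(c3ccccc3)C(C)(C)C)[C@H]2CC(=O)C=C(C)[C@]12C
F16 | step 13 | 9α-silyloxymethyl analogue of 20 | CC(=O)O[C@H]1[C@H](OC(=O)C(C)C)[C@](C)(O)[C@](C)(CO[Si](c3ccccc3)(c3ccccc3)C(C)(C)C)[C@H]2CC3(SCCS3)C=C(C)[C@]12C
F17 | step 13 | 11-O-tert-butyldiphenylsilyl ether of 24 | CC(=O)O[C@H]1[C@H](OC(=O)C(C)C)[C@](C)(O)[C@](C)(CO[Si](c3ccccc3)(c3ccccc3)C(C)(C)C)[C@H]2CCC=C(C)[C@]12C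
F18 | step 2 | 3-methyl-2,4-bis(trimethylsilyloxy)penta-1,3-diene | C=C(O[Si](C)(C)C)C(C)=C(C)O[Si](C)(C)C
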